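The earlier runs and the new flask are simulated for an exercise, and the scatter is random.

The theta run, charged with 0.12 mM of free catalyst, has nearly stopped at 57.9% of target by 2.50 h, while the epsilon run, with 0.38 mM, reaches 94.0%. So I read the catalyst as a budget that gets spent.

| flask | starting material | gas phase | free catalyst | impurity | temperature | remark | time |
|---|---|---|---|---|---|---|---|
| epsilon | 0.050 M | 3.6 mM (held) | 0.38 mM | 37 µM | 110 °C | run made earlier |  |
| theta | 0.050 M | 3.6 mM (held) | 0.12 mM | 37 µM | 110 °C | run made earlier |  |
| Tuesday's | 0.012 M | 3.6 mM (held) | 0.25 mM | 150 µM | 110 °C |  | 4.0 h |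
| Saturday's | 0.050 M | 3.6 mM (held) | 0.25 mM | 37 µM | 110 °C |  | 4.0 h |

- epsilon (time / h: target / %): 0.333: 47.6; 0.833: 80.8; 1.50: 90.1; 2.50: 94.0
- theta (time / h: target / %): 0.333: 27.2; 0.833: 46.0; 1.50: 55.5; 2.50: 57.9

(each reading ± 1 percentage point)

- the numbers in the tables scatter by 1 percentage point (one standard deviation)
- at the start none of the gas phase is in solution
- no earlier run changes the charge of impurity; that part of a forecast is a guess

* which one finishes higher in amount of target, in percent of the starting material charged ("neither" within 2 percentage points) (Tuesday's / Saturday's / neither)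
* amount of target at the end, in percent of the starting material charged, Tuesday's
* amount of target at the end, in percent of the starting material charged, Saturday's

Let y be the final fraction of target. I define the catalyst budget κ as −ln(1−y) per unit of free catalyst charged: 7.21 mM⁻¹ from the theta run. This treats the loss of starting material as pseudo-first-order, so that dilution leaves y unchanged, and no run tests that assumption. Going round once more, I put κ into the epsilon run and get 93.5% against the reading of 94.0%, so I keep κ for 37 µM of impurity. Saturday's, with 0.25 mM of catalyst and that same impurity, then gives 83.5%.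

Now I turn the question round. To come within 2 percentage points of that, Tuesday's needs 0.234 mM of working catalyst, so it can lose 15.9 µM. But it carries 113 µM of extra impurity, which is far more than that allowance. If each extra impurity took one catalyst, Tuesday's would reach 62.8%. I therefore expect Saturday's to win, with Tuesday's between these two figures.

The forecast also says Saturday's, with 84% for Saturday's and 68% for Tuesday's. Of the impurity it writes “The runs cannot settle this”, and its guess lies inside my range.

The flask gives Saturday's, with 84.4% for Saturday's and 72.4% for Tuesday's.

    gas phase ⇌ dissolved gas, rate k1*(csat - [dissolved gas]) (kL = 0.00800 s⁻¹)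
    dissolved gas → decomposed reagent (k = 8.80 × 10⁻⁴ s⁻¹, Ea = 113 kJ mol⁻¹)
    free catalyst → spent catalyst A (k = 5.00 × 10⁻⁴ s⁻¹, Ea = 109 kJ mol⁻¹)
    starting material + dissolved gas + free catalyst → free catalyst + target (k = 2300 M⁻² s⁻¹, Ea = 36.0 kJ mol⁻¹)
    free catalyst + impurity → spent catalyst B (k = 1600 M⁻¹ s⁻¹, Ea = 50.0 kJ mol⁻¹)
    (constants at 110 °C)

At 4.00 h, Tuesday's holds spent catalyst B at 60.0% of the catalyst charged, with impurity at 0% of its own charge. Read through κ, Tuesday's target corresponds to an apparent catalyst loss of 71.3 µM, more than the allowance. A neighbour flask, like Tuesday's but charged with 6.3 × 10⁻⁵ M of free catalyst, starts below that loss, so if it suffers the same loss, the reckoning with κ gives it no working catalyst and no target. The computed flask gives 0.0132% of target, with impurity at 58% of its own charge.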